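## Retrosynthetic overview

- Numbering (bicyclo[3.3.1]nonane): C1 bridgehead with isobutyryl, C2–C4 enolised 1,3-dione, C5 bridgehead CH, C6 CH2, C7 CH(prenyl), C8 quaternary C(CH3)(homogeranyl), C9 bridging C=O; ring 1 = C1-C8-C7-C6-C5-C9, ring 2 = C1-C2-C3-C4-C5-C9.
- Last disconnection: ring 2 at C1–C2 and C4–C5, a malonyl bridge laid over the enol ether of a 2-acylcyclohexanone (Effenberger-type annulation).
- Key disconnection: ring 1 at C1–C9 and C7–C8, an enantioselective Diels–Alder union of the C18 (E)-enone C8=C1–C(=O)i-Pr (from farnesol) with the C9 1-silyloxydiene C9=C5–C6=C7 that carries the prenyl group on C7.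
- Enabling feature: in ring 1 the oxygen-bearing C9 is bonded to C1, whose exocyclic isobutyryl C=O is conjugated in the retron with C1=C8, and C7 stands 1,4 to C9. Ring 1 is thus the "ortho", endo adduct of a 1-oxydiene and a β,β-disubstituted enone, and the E geometries of both partners give the cis array prenyl (C7) / methyl (C8) / acyl (C1).
- Ring order: ring 1 first (step 6); then C5=C6 is saturated and C9 raised to the ketone; ring 2 last (step 11).

Key step: step 6

Assumption 1: (2E,6E)-farnesol and 5-methylhex-4-enal are taken as catalogue compounds (the aldehyde is otherwise available from 2-methylbut-3-en-2-ol by Claisen rearrangement).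
Assumption 2: the mode of action of the chiral boron Lewis acid in step 6 is taken from the usual model for a carbonyl-bound s-cis enone, with the reacting face chosen by the catalyst enantiomer.

## Route

Step 1
Reactants: 1 (2E,6E)-farnesol
Product: 2 (2E,6E)-farnesal
Conditions: MnO2 (activated, excess), CH2Cl2, rt
Reagents that add atoms: none
Why: Allylic oxidation with activated MnO2 should convert the primary allylic alcohol into the enal without touching the isolated alkenes and without loss of the (2E) geometry.

Step 2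
Reactants: 2 (2E,6E)-farnesal
Product: 3 (4E,8E)-2,5,9,13-tetramethyltetradeca-4,8,12-trien-3-ol (racemic at C3)
Conditions: i-PrMgCl, THF, −78 → 0 °C; aq NH4Cl
Reagents that add atoms: isopropylmagnesium chloride CC(C)[Mg]Cl
Why: Grignard 1,2-addition to the enal should win over conjugate addition at the β,β-disubstituted position; the carbinol centre forms as a racemate and is removed in step 3.

Step 3
Reactants: 3 (4E,8E)-2,5,9,13-tetramethyltetradeca-4,8,12-trien-3-ol
Product: 4 (4E,8E)-2,5,9,13-tetramethyltetradeca-4,8,12-trien-3-one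
Conditions: Dess–Martin periodinane, CH2Cl2, 0 °C → rt
Reagents that add atoms: none
Why: Dess–Martin oxidation of the secondary allylic alcohol should give the (E)-enone (acyl cis to the methyl group) under conditions that do not isomerise the trisubstituted C=C.

Step 4
Reactants: 5 5-methylhex-4-enal
Product: 6 (2E)-7-methylocta-2,6-dienal
Conditions: Ph3P=CHCHO, toluene, 80 °C
Reagents that add atoms: (triphenylphosphoranylidene)acetaldehyde O=CC=P(c1ccccc1)(c1ccccc1)c1ccccc1
Why: Wittig olefination with the stabilised formylmethylene ylide should give the (E)-enal.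

Step 5
Reactants: 6 (2E)-7-methylocta-2,6-dienal
Product: 7 (1E,3E)-7-methyl-1-(triisopropylsilyloxy)octa-1,3,6-triene
Conditions: i-Pr3SiOTf, Et3N, Et2O, 0 °C → rt
Reagents that add atoms: triisopropylsilyl trifluoromethanesulfonate CC(C)[Si](OS(=O)(=O)C(F)(F)F)(C(C)C)C(C)C
Why: Soft enolisation (γ-deprotonation of the silyl-activated enal) with O-silylation should give the 1-silyloxy-1,3-diene, of which the (1E,3E) isomer is expected to predominate and is the only one able to reach the s-cis conformation needed in step 6.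

Step 6
Reactants: 4 (4E,8E)-2,5,9,13-tetramethyltetradeca-4,8,12-trien-3-one; 7 (1E,3E)-7-methyl-1-(triisopropylsilyloxy)octa-1,3,6-triene
Product: 8 1-[(1S,2R,5S,6R)-6-[(3E)-4,8-dimethylnona-3,7-dien-1-yl]-6-methyl-5-(3-methylbut-2-en-1-yl)-2-(triisopropylsilyloxy)cyclohex-3-en-1-yl]-2-methylpropan-1-one (silyloxy, acyl, methyl and prenyl all cis)
Conditions: 1-(2-methylphenyl)-3,3-diphenyltetrahydro-1H,3H-pyrrolo[1,2-c][1,3,2]oxazaborole (20 mol %, enantiomer giving the drawn configuration of 8), HN(SO2CF3)2 (20 mol %), CH2Cl2, −78 → −20 °C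
Reagents that add atoms: none
Why: Proposed new method: the cationic chiral boron Lewis acid binds the carbonyl oxygen of the s-cis enone 4 and lowers its LUMO, so that the 1-silyloxydiene 7 should add in a concerted but asynchronous [4+2] in which the C7–C8 bond (diene terminus para to the oxygen donor onto the β-carbon) runs ahead of the C9–C1 bond. The closest known reactions are oxazaborolidinium-catalysed enantioselective Diels–Alder reactions of acyclic enones with silyloxydienes and Lewis-acid or high-pressure Diels–Alder reactions of β,β-disubstituted enones; new is their combination, a β,β-disubstituted acyclic enone that forms a quaternary carbon under asymmetric catalysis. The only ring closed is the cyclohexene that becomes ring 1 (C1, C8, C7, C6, C5, C9), by intermolecular suprafacial–suprafacial [4+2] cycloaddition. The (E) geometry of 4 is transferred, so methyl on C8 and acyl on C1 end up cis, and the (1E,3E) geometry of 7 places prenyl on C7 and silyloxy on C9 cis. The endo transition state (acyl and the small methyl group under the diene, the long chain outside) relates the two pairs and gives prenyl on C7 cis to methyl on C8 as in the target, while the absolute configuration comes from the catalyst, which shields one face of the bound enone. The step needs regioselectivity (C7 to C8, not C7 to C1), secured by the donor oxygen on C9 and the acceptor carbonyl on C1, and chemoselectivity among six C=C bonds, secured because only the enone double bond is activated.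

Step 7
Reactants: 8 silyl ether adduct
Product: 9 1-[(1S,2R,5S,6R)-6-[(3E)-4,8-dimethylnona-3,7-dien-1-yl]-2-hydroxy-6-methyl-5-(3-methylbut-2-en-1-yl)cyclohex-3-en-1-yl]-2-methylpropan-1-one
Conditions: n-Bu4NF, AcOH (1:1), THF, 0 °C → rt
Reagents that add atoms: none
Why: Fluoride-mediated desilylation should free the allylic alcohol, and buffering with acetic acid should suppress retro-aldol cleavage and β-elimination of the β-hydroxy ketone.

Step 8
Reactants: 9 allylic alcohol
Product: 10 1-[(1S,2R,5R,6R)-6-[(3E)-4,8-dimethylnona-3,7-dien-1-yl]-2-hydroxy-6-methyl-5-(3-methylbut-2-en-1-yl)cyclohexyl]-2-methylpropan-1-one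
Conditions: KO2C–N=N–CO2K, AcOH, MeOH, 0 °C → rt
Reagents that add atoms: none
Why: Diimide reduction (concerted syn transfer of H2) should saturate the cis-disubstituted ring alkene much faster than the three trisubstituted side-chain alkenes and leaves the ketone alone.

Step 9
Reactants: 10 saturated β-hydroxy ketone
Product: 11 (3R,4R)-3-[(3E)-4,8-dimethylnona-3,7-dien-1-yl]-3-methyl-4-(3-methylbut-2-en-1-yl)-2-(2-methylpropanoyl)cyclohexan-1-one (C2 epimers and enol forms)
Conditions: Dess–Martin periodinane, CH2Cl2, rt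
Reagents that add atoms: none
Why: Dess–Martin oxidation should give the 2-acylcyclohexanone; C1 becomes an enolisable centre of no consequence, whereas C7 and C8 cannot enolise and stay fixed.

Step 10
Reactants: 11 2-acylcyclohexanone
Product: 12 1-[(5R,6R)-6-[(3E)-4,8-dimethylnona-3,7-dien-1-yl]-2-methoxy-6-methyl-5-(3-methylbut-2-en-1-yl)cyclohex-1-en-1-yl]-2-methylpropan-1-one
Conditions: Me3SiCHN2, MeOH–toluene (1:4), 0 °C → rt
Reagents that add atoms: (trimethylsilyl)diazomethane C[Si](C)(C)C=[N+]=[N-]
Why: O-methylation of the strongly enolised β-diketone by the diazoalkane should give the methyl enol ether, the substrate type of the Effenberger cyclisation; a regioisomeric enol ether would converge in step 11.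

Step 11
Reactants: 12 methyl enol ether; 13 malonyl dichloride
Product: 15 target (1R,5R,7S,8R), via acid chloride 14 (not isolated)
Conditions: Et2O, −20 °C → rt; then H2O
Reagents that add atoms: none
Why: Proposed new method: following the mechanism of the Effenberger cyclisation, the enol ether (through its cross-conjugated isomer formed under the HCl released) should be C-acylated at C5 to give 14, the enol ether carbon C1 should then attack the second acyl chloride intramolecularly on the ring face anti to the C7 prenyl group (the only cis-diaxial bridge that leaves prenyl equatorial, which sets C1 and C5), and chloride should demethylate the oxocarbenium ion to the enolised trione; the closest known reaction is the Effenberger α,α'-annulation of cyclohexanone methyl or silyl enol ethers with malonyl dichloride, which also builds quaternary bridgeheads but has not been shown on a 2-acyl enol ether.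

## Compound list

1 | (2E,6E)-farnesol | CC(C)=CCC/C(C)=C/CC/C(C)=C/CO | starting material
2 | (2E,6E)-farnesal | CC(C)=CCC/C(C)=C/CC/C(C)=C/C=O | intermediate
3 | (4E,8E)-2,5,9,13-tetramethyltetradeca-4,8,12-trien-3-ol (racemic) | CC(C)=CCC/C(C)=C/CC/C(C)=C/C(O)C(C)C | intermediate
4 | (4E,8E)-2,5,9,13-tetramethyltetradeca-4,8,12-trien-3-one | CC(C)=CCC/C(C)=C/CC/C(C)=C/C(=O)C(C)C | intermediate
5 | 5-methylhex-4-enal | CC(C)=CCCC=O | starting material
6 | (2E)-7-methylocta-2,6-dienal | CC(C)=CCC/C=C/C=O | intermediate
7 | (1E,3E)-7-methyl-1-(triisopropylsilyloxy)octa-1,3,6-triene | CC(C)=CC/C=C/C=C/O[Si](C(C)C)(C(C)C)C(C)C | intermediate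
8 | 1-[(1S,2R,5S,6R)-6-[(3E)-4,8-dimethylnona-3,7-dien-1-yl]-6-methyl-5-(3-methylbut-2-en-1-yl)-2-(triisopropylsilyloxy)cyclohex-3-en-1-yl]-2-methylpropan-1-one | CC(C)=CCC/C(C)=C/CC[C@]1(C)[C@@H](CC=C(C)C)C=C[C@@H](O[Si](C(C)C)(C(C)C)C(C)C)[C@H]1C(=O)C(C)C | intermediate
9 | 1-[(1S,2R,5S,6R)-6-[(3E)-4,8-dimethylnona-3,7-dien-1-yl]-2-hydroxy-6-methyl-5-(3-methylbut-2-en-1-yl)cyclohex-3-en-1-yl]-2-methylpropan-1-one | CC(C)=CCC/C(C)=C/CC[C@]1(C)[C@@H](CC=C(C)C)C=C[C@@H](O)[C@H]1C(=O)C(C)C | intermediate
10 | 1-[(1S,2R,5R,6R)-6-[(3E)-4,8-dimethylnona-3,7-dien-1-yl]-2-hydroxy-6-methyl-5-(3-methylbut-2-en-1-yl)cyclohexyl]-2-methylpropan-1-one | CC(C)=CCC/C(C)=C/CC[C@]1(C)[C@@H](CC=C(C)C)CC[C@@H](O)[C@H]1C(=O)C(C)C | intermediate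
11 | (3R,4R)-3-[(3E)-4,8-dimethylnona-3,7-dien-1-yl]-3-methyl-4-(3-methylbut-2-en-1-yl)-2-(2-methylpropanoyl)cyclohexan-1-one (C2 epimers, enolised) | CC(C)=CCC/C(C)=C/CC[C@]1(C)[C@@H](CC=C(C)C)CCC(=O)C1C(=O)C(C)C | intermediate
12 | 1-[(5R,6R)-6-[(3E)-4,8-dimethylnona-3,7-dien-1-yl]-2-methoxy-6-methyl-5-(3-methylbut-2-en-1-yl)cyclohex-1-en-1-yl]-2-methylpropan-1-one | CC(C)=CCC/C(C)=C/CC[C@]1(C)[C@@H](CC=C(C)C)CCC(OC)=C1C(=O)C(C)C | intermediate
13 | malonyl dichloride (propanedioyl dichloride) | O=C(Cl)CC(=O)Cl | starting material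
14 | 3-[(4R,5S)-4-[(3E)-4,8-dimethylnona-3,7-dien-1-yl]-2-methoxy-4-methyl-5-(3-methylbut-2-en-1-yl)-3-(2-methylpropanoyl)cyclohex-2-en-1-yl]-3-oxopropanoyl chloride (C1 epimers) | CC(C)=CCC/C(C)=C/CC[C@]1(C)[C@@H](CC=C(C)C)CC(C(=O)CC(=O)Cl)C(OC)=C1C(=O)C(C)C | intermediate
15 | (1R,5R,7S,8R)-8-[(3E)-4,8-dimethylnona-3,7-dien-1-yl]-4-hydroxy-8-methyl-7-(3-methylbut-2-en-1-yl)-1-(2-methylpropanoyl)bicyclo[3.3.1]non-3-ene-2,9-dione | CC(C)=CCC/C(C)=C/CC[C@]1(C)[C@@H](CC=C(C)C)C[C@H]2C(=O)[C@]1(C(=O)C(C)C)C(=O)C=C2O | target

## Step count and risks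

Total step count: 11. Longest linear sequence: 9 steps (steps 1, 2, 3, 6, 7, 8, 9, 10, 11).

Steps most likely to fail:

1. Step 6 (Proposed new method). The Lewis acid may divert the reaction: silyl transfer after the first C–C bond would give an open-chain conjugate adduct that cannot close, the activated enone may undergo cation–olefin cyclisation of its polyene chain, and facial discrimination may be poor. Fallback, from 4 and 7 back to 8: the uncatalysed Diels–Alder reaction at 12–15 kbar (CH2Cl2, 40 °C), a known remedy for β,β-disubstituted enones, should give the endo adduct as a racemate, that is 8 together with its mirror image, the (1R,2S,5R,6S) adduct F1. Absolute control is then moved from the cycloaddition to a separation: preparative HPLC on a chiral stationary phase (amylose tris(3,5-dimethylphenylcarbamate)) should return enantiopure 8.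

2. Step 11 (Proposed new method). After the first C-acylation, acylation on oxygen (lactone formation towards a fused hydroxypyranone) may outrun C-acylation at the hindered C1, and the HCl released may add to or cyclise the side-chain alkenes. Fallback, from 11 to 15 by known reactions:
   - Michael addition of 11 to acrolein (DBU cat., MeCN) should alkylate C1 anti to the axial C8 methyl group and give the keto aldehyde F2.
   - Base-mediated intramolecular aldol addition from C5 to the aldehyde should close ring 2 as the ketol F3.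
   - Dess–Martin oxidation should give the 4,9-dione F4.
   - IBX dehydrogenation (DMSO–toluene, 70 °C) should give the enedione F5.
   - Nucleophilic epoxidation (t-BuOOH, DBU) should give the epoxy ketone F6.
   - Isomerisation of the α,β-epoxy ketone to the 1,3-diketone with Pd(PPh3)4 and 1,2-bis(diphenylphosphino)ethane (toluene, 80 °C) should deliver 15.

3. Step 5. Kinetic γ-deprotonation may give the (3Z)-diene or an isomer mixture; such dienes cannot adopt the s-cis conformation and the cycloaddition would stall. Fallback, from 6 back to 7: enol acetylation under equilibrating conditions (isopropenyl acetate, TsOH cat., 90 °C) should give the thermodynamic (1E,3E)-7-methylocta-1,3,6-trien-1-yl acetate F7. Cleavage with MeLi (2 equiv, THF, −78 °C) releases the lithium dienolate with retention of geometry, and trapping with i-Pr3SiCl should give 7.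

## Further compounds

F1 | step 6 | enantiomer of 8, 1-[(1R,2S,5R,6S)-6-[(3E)-4,8-dimethylnona-3,7-dien-1-yl]-6-methyl-5-(3-methylbut-2-en-1-yl)-2-(triisopropylsilyloxy)cyclohex-3-en-1-yl]-2-methylpropan-1-one | CC(C)=CCC/C(C)=C/CC[C@@]1(C)[C@H](CC=C(C)C)C=C[C@H](O[Si](C(C)C)(C(C)C)C(C)C)[C@@H]1C(=O)C(C)C
F2 | step 11 | 3-[2-[(3E)-4,8-dimethylnona-3,7-dien-1-yl]-2-methyl-3-(3-methylbut-2-en-1-yl)-1-(2-methylpropanoyl)-6-oxocyclohexyl]propanal (configuration at C1, C7, C8 as in 15) | CC(C)=CCC/C(C)=C/CC[C@]1(C)[C@@H](CC=C(C)C)CCC(=O)[C@]1(C(=O)C(C)C)CCC=O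
F3 | step 11 | 8-[(3E)-4,8-dimethylnona-3,7-dien-1-yl]-4-hydroxy-8-methyl-7-(3-methylbut-2-en-1-yl)-1-(2-methylpropanoyl)bicyclo[3.3.1]nonan-9-one (C1, C5, C7, C8 as in 15; C4 epimers) | CC(C)=CCC/C(C)=C/CC[C@]1(C)[C@@H](CC=C(C)C)C[C@H]2C(=O)[C@]1(C(=O)C(C)C)CCC2O
F4 | step 11 | 8-[(3E)-4,8-dimethylnona-3,7-dien-1-yl]-8-methyl-7-(3-methylbut-2-en-1-yl)-1-(2-methylpropanoyl)bicyclo[3.3.1]nonane-4,9-dione (C1, C5, C7, C8 as in 15) | CC(C)=CCC/C(C)=C/CC[C@]1(C)[C@@H](CC=C(C)C)C[C@H]2C(=O)[C@]1(C(=O)C(C)C)CCC2=O
F5 | step 11 | 8-[(3E)-4,8-dimethylnona-3,7-dien-1-yl]-8-methyl-7-(3-methylbut-2-en-1-yl)-1-(2-methylpropanoyl)bicyclo[3.3.1]non-2-ene-4,9-dione (C1, C5, C7, C8 as in 15) | CC(C)=CCC/C(C)=C/CC[C@]1(C)[C@@H](CC=C(C)C)C[C@H]2C(=O)[C@]1(C(=O)C(C)C)C=CC2=O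
F6 | step 11 | 2,3-epoxide of F5 (2,3-epoxy-4,9-dione; C1, C5, C7, C8 as in 15) | CC(C)=CCC/C(C)=C/CC[C@]1(C)[C@@H](CC=C(C)C)C[C@H]2C(=O)[C@]1(C(=O)C(C)C)C3OC3C2=O
F7 | step 5 | (1E,3E)-7-methylocta-1,3,6-trien-1-yl acetate | CC(C)=CC/C=C/C=C/OC(C)=O
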